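**Remark on the chemistry (assumption):** the target has no stereocentre, and both biaryl axes carry a para-substituted, locally symmetric ring. It is therefore achiral, "the single enantiomer given" is the compound itself, and no stereocontrol is needed.

**Compound numbering**

- 1: 4-(benzyloxy)benzyl chloride
- 2: diethyl oxalate
- 3: [4-(benzyloxy)benzyl]magnesium chloride (not isolated)
- 4: ethyl 3-[4-(benzyloxy)phenyl]-2-oxopropanoate
- 5: ethyl 3,6-bis[4-(benzyloxy)phenyl]-2,4,5-trioxohexanoate (not isolated)
- 6: 2,5-dihydroxy-3,6-bis[4-(benzyloxy)phenyl]cyclohexa-2,5-diene-1,4-dione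
- 7: dichlorodiphenylmethane
- 8: 4,7-bis[4-(benzyloxy)phenyl]-2,2-diphenyl-1,3-benzodioxole-5,6-dione
- 9: benzoyl chloride
- 10: 4,7-bis[4-(benzyloxy)phenyl]-2,2-diphenyl-1,3-benzodioxole-5,6-diol (not isolated)
- 11: 4,7-bis[4-(benzyloxy)phenyl]-2,2-diphenyl-1,3-benzodioxole-5,6-diyl dibenzoate
- 12: the target, 4,4'',5',6'-tetrahydroxy-[1,1':4',1''-terphenyl]-2',3'-diyl dibenzoate

## Analysis of the target

The target is a p-terphenyl. Two 4-hydroxyphenyl rings (A and C) sit on C1' and C4' of a hexasubstituted central benzene ring B, and the other four carbons of ring B all carry oxygen: benzoates on C2' and C3', free hydroxyls on C5' and C6'. There is no stereogenic element; the molecule has a time-averaged twofold axis through the midpoints of C2'–C3' and C5'–C6'. The sensitive groups are the electron-rich catechol at C5'/C6' (aerial oxidation to an o-quinone), the two base-labile aryl benzoates, and phenols of two kinds that must be told apart. The first difficulty is ring B itself: every position is substituted and each biaryl bond is flanked by two oxygens. The second is that the four oxygens of a 1,2,4,5-tetraoxygenated ring must be divided into one adjacent pair of esters and one adjacent pair of hydroxyls. Because C1' and C4' separate the two pairs, a benzoate cannot migrate from one pair to the other, so a wrong distribution cannot be repaired by equilibration. Simple acylation at the quinone or hydroquinone level puts one ester on each pair (the para pattern).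

The route uses two features of this structure. First, ring B is twice the unit aryl–C–C(O)–C(O): Ar–C1'–C2'(O)–C3'(O) and Ar–C4'–C5'(O)–C6'(O), two arylpyruvate C9 units joined head to tail through C3'–C4' and C6'–C1'. This is the presumed biosynthetic dimerization to the terphenylquinone atromentin. Second, the O2'/O3' diester with the O5'/O6' diol is the reduced form of the o-quinonoid tautomer of that quinone.

## Retrosynthetic reasoning

**12 from 11.** The last cut removes only protecting groups: the two benzyl ethers on rings A and C and the diphenylmethylene ketal across O5'/O6'. All three are benzylic C–O bonds, so one hydrogenolysis should cleave them under neutral conditions. The aryl benzoates and the ester distribution stay untouched, and no free hydroxyl ever sits next to a benzoate.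

**11 from 8.** The two benzoate C–O bonds are cut next. Both esters go onto catechol 10, which arises in the flask by two-electron reduction of o-quinone 8. The redox state, not reagent selectivity, decides which oxygen pair is acylated: in 8 one pair is locked in the ketal and the other pair is the o-quinone.

**8 from 6.** The ketal C–O bonds are cut. Quinone 6 has four oxygens, but only its o-quinonoid tautomer offers two hydroxyls on adjacent carbons. A bridging electrophile can therefore be taken up once only, and the product must be an o-quinone. The desymmetrization is self-limiting and needs no statistical mono-protection.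

**6 from two molecules of 4 (key disconnection).** Ring B is cut at C3'–C4' and C6'–C1' (C1–C6 and C3–C4 in the numbering of 6). This gives two identical arylpyruvate esters 4; each supplies one aryl-bearing carbon and one complete O,O pair. The forward reaction is a twofold Claisen condensation: the benzylic carbon of each unit is acylated by the ester carbonyl of the other. It builds the whole hexasubstituted ring, both aryl–ring attachments included, without halogenation or cross-coupling.

**4 from 1 and 2.** The C2–C3 bond of the keto ester is cut to a benzylic nucleophile (3, from 1) and the oxalate diester 2, a standard one-step entry to arylpyruvates.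

## Alternatives that were turned down

**Alternative 1:** the textbook cut of both biaryl bonds (C1'–ring A and C4'–ring C).
- Forward key step: twofold Suzuki–Miyaura coupling of 4,7-dibromo-5,6-bis(methoxymethoxy)-1,3-benzodioxole A1 with an O-benzyl-protected 4-hydroxyphenylboron reagent to give terphenyl A2.
- Reason turned down: A1 must first be built by about five linear oxidation, protection and bromination steps before any C–C bond is made. Each coupling forms a biaryl bond with two ortho oxygens. The methylenedioxy group of A2 must later be removed oxidatively beside electron-rich rings. The route would be at least twice as long as the one chosen.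

**Alternative 2:** cut C6'–C1' and C2'–C3'... more precisely, the two bonds joining a C4 unit (both aryl-bearing carbons and one O,O pair) to a C2 unit (the other pair).
- Forward key step: [4+2] cycloaddition of cyclopentadienone ketal A3 (from a 1,3-diarylacetone and an oxalate ester through a cyclopentanetrione) with a 1,2-diborylated alkyne, then cheletropic loss of CO, to give bis-boronate A4.
- Reason turned down: this would differentiate the two oxygen pairs in the ring-forming step. However, no stable alkyne carries two hydroxy or acyloxy groups, so the C2 partner must be a surrogate. A4 then needs oxidation of two hindered C–B bonds before it reaches the stage of 10. Alkene surrogates would aromatize by β-elimination with loss of one oxygen instead of by dehydrogenation. The result is about seven steps with three uncertain ones (ketal formation on the trione, a very crowded cycloaddition, double C–B oxidation).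

**Alternative 3:** electrocyclic ring expansion of a squarate-derived cyclobutenone.
- Forward key step: addition of a separately prepared 1-aryl-2-alkoxyvinyl organometallic to aryl squarate A5, thermal 4π opening to a dienylketene, 6π closure and oxidation to quinone A6.
- Reason turned down: a C2-symmetric core would be assembled unsymmetrically, with each aryl group introduced in its own sequence and a cryogenic organometallic addition of demanding regiochemistry. The product A6 is only the dialkyl ether of 6, so dealkylation and the whole differentiation problem remain.

Key step: step 2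

## Route

**Step 1**
Reactants: 1 4-(benzyloxy)benzyl chloride; 2 diethyl oxalate
Product: 4 ethyl 3-[4-(benzyloxy)phenyl]-2-oxopropanoate, via [4-(benzyloxy)benzyl]magnesium chloride 3 (not isolated)
Conditions: Mg turnings, THF, 0 °C (slow addition of 1); then cannulation into 2 (3 equiv), THF, −78 °C; aq. NH4Cl
Reagents that add atoms: diethyl oxalate (2), CCOC(=O)C(=O)OCC; magnesium, [Mg] (kept only in intermediate 3)
Why: Grignard acylation with an oxalate diester; the tetrahedral magnesium hemiketal alkoxide is stable at −78 °C and collapses to the α-keto ester only on work-up, so inverse addition to excess 2 should prevent a second addition.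

**Step 2**
Reactants: 4 ethyl 3-[4-(benzyloxy)phenyl]-2-oxopropanoate (two molecules)
Product: 6 2,5-dihydroxy-3,6-bis[4-(benzyloxy)phenyl]cyclohexa-2,5-diene-1,4-dione, via open-chain trioxohexanoate 5 (not isolated)
Conditions: NaH (1.1 equiv per 4), THF, 0 °C; then PhMe, 110 °C, EtOH distilled off; 1 M HCl
Reagents that add atoms: none
Why: Proposed new method: a twofold Claisen self-condensation of a 3-arylpyruvate ester, in which the benzylic carbon of one sodium enolate is acylated by the ester carbonyl of a second to give 5, and the remaining enolate carbon of 5 then attacks the remaining ester to close ring B; the closest known reaction types are the alkali-metal-mediated self-condensation of aliphatic α-keto esters to 3,6-dialkyl-2,5-dihydroxy-1,4-benzoquinones and the enzymatic thioester version of this dimerization of 4-hydroxyphenylpyruvate. The ring closure is a 6-(enolendo)-exo-trig Dieckmann-type acylation, which is allowed, and the resulting cyclohexanetetraone tautomerizes at once to the dihydroxyquinone. No stereocentre is formed. The selectivity needed is acyl substitution at the ester (Claisen) over addition to the ketone carbonyl (aldol, then lactonization), which is the usual fate of arylpyruvates under partial deprotonation. It should be secured by converting 4 completely into its enolate before heating, so that no free ketone carbonyl is present and the ester is the only electrophilic carbon. O-acylated enol esters that may form are themselves acyl donors and should funnel to the C-acylated product. The driving force is the product dianion, a double vinylogous carboxylate expected to leave the aprotic medium as its disodium salt, together with removal of ethanol, which should make both acylations irreversible. Only one constitution can result, because the sole nucleophilic carbon is benzylic and the sole acyl donor is the ester.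

**Step 3**
Reactants: 6 2,5-dihydroxy-3,6-bis[4-(benzyloxy)phenyl]cyclohexa-2,5-diene-1,4-dione; 7 dichlorodiphenylmethane
Product: 8 4,7-bis[4-(benzyloxy)phenyl]-2,2-diphenyl-1,3-benzodioxole-5,6-dione
Conditions: Cs2CO3 (2.2 equiv), 7 (1.2 equiv, slow addition), dry MeCN, 60 °C; non-aqueous work-up
Reagents that add atoms: dichlorodiphenylmethane (7), ClC(Cl)(c1ccccc1)c1ccccc1
Why: Proposed new method: the dianion of 6 is a double vinylogous carboxylate, so O-alkylation by the readily ionizing gem-dichloride gives an α-chloro ether whose oxocarbenium ion should be captured by the oxygen on the neighbouring ring carbon (five-membered ring), leaving the other two oxygens as an o-quinone; only one ketal can form because 6 offers only one such pair at its oxidation level. The closest known reaction types are O-alkylation of hydroxyquinone salts at the vinylogous carbonyl oxygen to give o-quinone ethers and diphenylmethylene ketal formation from catechols with this reagent.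

**Step 4**
Reactants: 8 4,7-bis[4-(benzyloxy)phenyl]-2,2-diphenyl-1,3-benzodioxole-5,6-dione; 9 benzoyl chloride
Product: 11 4,7-bis[4-(benzyloxy)phenyl]-2,2-diphenyl-1,3-benzodioxole-5,6-diyl dibenzoate, via catechol 10 (not isolated)
Conditions: Na2S2O4, THF–H2O (degassed), rt, argon; then crude 10, 9 (3 equiv), pyridine, DMAP (cat.), CH2Cl2, 0 °C to rt
Reagents that add atoms: benzoyl chloride (9), O=C(Cl)c1ccccc1
Why: Dithionite reduction of an o-quinone to its catechol followed by DMAP-catalysed acylation of both phenols (reductive acylation in two stages); the other oxygen pair is locked in the ketal, so the esters can only go onto the pair that was the quinone, and benzyl ethers and ketal are inert to both stages.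

**Step 5**
Reactants: 11 4,7-bis[4-(benzyloxy)phenyl]-2,2-diphenyl-1,3-benzodioxole-5,6-diyl dibenzoate
Product: 12 4,4'',5',6'-tetrahydroxy-[1,1':4',1''-terphenyl]-2',3'-diyl dibenzoate (target)
Conditions: H2 (1 atm), Pd(OH)2/C, EtOAc–THF, rt; filtration and concentration under argon
Reagents that add atoms: none
Why: Catalytic hydrogenolysis of the two benzyl aryl ethers and of the two benzylic C–O bonds of the diphenylmethylene ketal; aryl benzoates are not hydrogenolysed, and under neutral conditions no ester cleavage or transfer should occur.

## Compound list

1 | 4-(benzyloxy)benzyl chloride | ClCc1ccc(OCc2ccccc2)cc1 | starting material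
2 | diethyl oxalate | CCOC(=O)C(=O)OCC | starting material
3 | [4-(benzyloxy)benzyl]magnesium chloride | Cl[Mg]Cc1ccc(OCc2ccccc2)cc1 | intermediate (not isolated)
4 | ethyl 3-[4-(benzyloxy)phenyl]-2-oxopropanoate | CCOC(=O)C(=O)Cc1ccc(OCc2ccccc2)cc1 | intermediate
5 | ethyl 3,6-bis[4-(benzyloxy)phenyl]-2,4,5-trioxohexanoate (racemic, enolizable; present as its sodium enolate) | CCOC(=O)C(=O)C(c1ccc(OCc2ccccc2)cc1)C(=O)C(=O)Cc1ccc(OCc2ccccc2)cc1 | intermediate (not isolated)
6 | 2,5-dihydroxy-3,6-bis[4-(benzyloxy)phenyl]cyclohexa-2,5-diene-1,4-dione | O=C1C(O)=C(c2ccc(OCc3ccccc3)cc2)C(=O)C(O)=C1c1ccc(OCc2ccccc2)cc1 | intermediate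
7 | dichlorodiphenylmethane | ClC(Cl)(c1ccccc1)c1ccccc1 | starting material
8 | 4,7-bis[4-(benzyloxy)phenyl]-2,2-diphenyl-1,3-benzodioxole-5,6-dione | O=C1C(=O)C(c2ccc(OCc3ccccc3)cc2)=C2OC(c3ccccc3)(c3ccccc3)OC2=C1c1ccc(OCc2ccccc2)cc1 | intermediate
9 | benzoyl chloride | O=C(Cl)c1ccccc1 | starting material
10 | 4,7-bis[4-(benzyloxy)phenyl]-2,2-diphenyl-1,3-benzodioxole-5,6-diol | Oc1c(O)c(-c2ccc(OCc3ccccc3)cc2)c2OC(c3ccccc3)(c3ccccc3)Oc2c1-c1ccc(OCc2ccccc2)cc1 | intermediate (not isolated)
11 | 4,7-bis[4-(benzyloxy)phenyl]-2,2-diphenyl-1,3-benzodioxole-5,6-diyl dibenzoate | O=C(Oc1c(OC(=O)c2ccccc2)c(-c2ccc(OCc3ccccc3)cc2)c2OC(c3ccccc3)(c3ccccc3)Oc2c1-c1ccc(OCc2ccccc2)cc1)c1ccccc1 | intermediate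
12 | 4,4'',5',6'-tetrahydroxy-[1,1':4',1''-terphenyl]-2',3'-diyl dibenzoate | O=C(Oc1c(OC(=O)c2ccccc2)c(-c2ccc(O)cc2)c(O)c(O)c1-c1ccc(O)cc1)c1ccccc1 | target

## Step count and least certain steps

Total step count: 5. Longest linear sequence: 5 (step 2 joins two molecules of the same intermediate).

**Step 2 (key step, Proposed new method).** The most likely failure is carbon–carbon bond formation at the ketone carbonyl of any 4 that is not deprotonated (aldol addition followed by lactonization), outrunning acyl substitution at the deactivated ester of an enolate. The other possibility is that two anionic partners simply do not react. The fallback changes the disconnection of ring B from C3 + C3 to C4 + C2 and uses established reaction types. It sets out from 1 and 2 and comes back to the route at 6. Grignard reagent 3 (2.2 equiv, made from 1 as in step 1) is added to N,N'-dimethoxy-N,N'-dimethyloxamide in THF at 0 °C to give 1,4-bis[4-(benzyloxy)phenyl]butane-2,3-dione F1, the usual α-diketone synthesis from a Grignard reagent and an oxalic bis(N-methoxy-N-methylamide). F1 is then condensed with excess 2 under NaOEt in EtOH–toluene and acidified to give 6. This is an oxalate double Claisen annulation across the two benzylic methylene groups, the six-membered counterpart of the classical annulation of dibenzyl ketones with oxalate. The acyl donor is now the non-enolizable, strongly electrophilic oxalate, not the ester of an enolate.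

**Step 3 (Proposed new method).** The most likely failures are intermolecular O-alkylation leading to oligomeric ketals, consumption of the dichloride by adventitious water, and nucleophilic opening of the vinylogous o-quinone ketal during work-up with return to 6. The fallback uses ordinary catechol chemistry. It sets out from 6 and comes back to the route at 8. Compound 6 is reduced with Na2S2O4 to 3,6-bis[4-(benzyloxy)phenyl]benzene-1,2,4,5-tetrol F2, which is treated under argon with 7 (1.0 equiv) and K2CO3 in MeCN. Exposing the crude mixture to air should return unreacted F2 to 6 (removed by bicarbonate extraction and recycled) and convert the mono-ketal 10 into 8. Compound 8 is then separated by chromatography from the doubly protected by-product 4,8-bis[4-(benzyloxy)phenyl]-2,2,6,6-tetraphenylbenzo[1,2-d:4,5-d']bis[1,3]dioxole F3. This version is statistical and gives up the self-limiting character of step 3.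

**Step 1.** The most likely failures are Wurtz-type homocoupling of the electron-rich benzylic halide during magnesium insertion and a second addition of 3 to the keto ester if the low-temperature adduct collapses early. The fallback replaces the benzylic nucleophile by a benzylic electrophile with an acyl-anion equivalent. It sets out from 1 and comes back to the route at 4. The sodium salt of commercial ethyl 1,3-dithiane-2-carboxylate (NaH, DMF–toluene) is alkylated with 1 to give ethyl 2-[4-(benzyloxy)benzyl]-1,3-dithiane-2-carboxylate F4, and the dithioketal is removed with MeI and CaCO3 in aqueous MeCN to give 4.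

**Step 5.** The most likely failures are stalling of the ketal hydrogenolysis, because the ketal carbon is shielded by the two flanking aryl rings, while the benzyl ethers cleave normally, and aerial oxidation of the product catechol during isolation. The fallback removes the ketal by a different mechanism. It sets out from 11 and comes back to the route at 12. Hydrogenation over Pd/C is stopped once the benzyl ethers are gone, giving 4,7-bis(4-hydroxyphenyl)-2,2-diphenyl-1,3-benzodioxole-5,6-diyl dibenzoate F5. The ketal of F5 is then hydrolysed with TFA–H2O in CH2Cl2 at rt under argon to give 12; aryl benzoates should tolerate these conditions.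

## Further compounds

F1 | step 2 | 1,4-bis[4-(benzyloxy)phenyl]butane-2,3-dione | O=C(Cc1ccc(OCc2ccccc2)cc1)C(=O)Cc1ccc(OCc2ccccc2)cc1
F2 | step 3 | 3,6-bis[4-(benzyloxy)phenyl]benzene-1,2,4,5-tetrol | Oc1c(O)c(-c2ccc(OCc3ccccc3)cc2)c(O)c(O)c1-c1ccc(OCc2ccccc2)cc1
F3 | step 3 | 4,8-bis[4-(benzyloxy)phenyl]-2,2,6,6-tetraphenylbenzo[1,2-d:4,5-d']bis[1,3]dioxole | c1ccc(cc1)C1(c2ccccc2)Oc2c(O1)c(-c1ccc(OCc3ccccc3)cc1)c1OC(c3ccccc3)(c3ccccc3)Oc1c2-c1ccc(OCc2ccccc2)cc1
F4 | step 1 | ethyl 2-[4-(benzyloxy)benzyl]-1,3-dithiane-2-carboxylate | CCOC(=O)C1(Cc2ccc(OCc3ccccc3)cc2)SCCCS1
F5 | step 5 | 4,7-bis(4-hydroxyphenyl)-2,2-diphenyl-1,3-benzodioxole-5,6-diyl dibenzoate | O=C(Oc1c(OC(=O)c2ccccc2)c(-c2ccc(O)cc2)c2OC(c3ccccc3)(c3ccccc3)Oc2c1-c1ccc(O)cc1)c1ccccc1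
A1 | alternative 1 | 4,7-dibromo-5,6-bis(methoxymethoxy)-1,3-benzodioxole | COCOc1c(OCOC)c(Br)c2OCOc2c1Br
A2 | alternative 1 | 4,7-bis[4-(benzyloxy)phenyl]-5,6-bis(methoxymethoxy)-1,3-benzodioxole | COCOc1c(OCOC)c(-c2ccc(OCc3ccccc3)cc2)c2OCOc2c1-c1ccc(OCc2ccccc2)cc1
A3 | alternative 2 | 4,6-bis[4-(benzyloxy)phenyl]-2,2-diphenyl-5H-cyclopenta[d][1,3]dioxol-5-one | O=C1C(c2ccc(OCc3ccccc3)cc2)=C2OC(c3ccccc3)(c3ccccc3)OC2=C1c1ccc(OCc2ccccc2)cc1
A4 | alternative 2 | 2,2'-{4,7-bis[4-(benzyloxy)phenyl]-2,2-diphenyl-1,3-benzodioxole-5,6-diyl}bis(4,4,5,5-tetramethyl-1,3,2-dioxaborolane) | CC1(C)OB(OC1(C)C)c1c(B2OC(C)(C)C(C)(C)O2)c(-c2ccc(OCc3ccccc3)cc2)c2OC(c3ccccc3)(c3ccccc3)Oc2c1-c1ccc(OCc2ccccc2)cc1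
A5 | alternative 3 | 3-[4-(benzyloxy)phenyl]-4-(propan-2-yloxy)cyclobut-3-ene-1,2-dione | CC(C)OC1=C(c2ccc(OCc3ccccc3)cc2)C(=O)C1=O
A6 | alternative 3 | 3,6-bis[4-(benzyloxy)phenyl]-2-methoxy-5-(propan-2-yloxy)cyclohexa-2,5-diene-1,4-dione | COC1=C(c2ccc(OCc3ccccc3)cc2)C(=O)C(OC(C)C)=C(c2ccc(OCc3ccccc3)cc2)C1=O
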